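## Structural features

The target is an achiral octaphenol made of two different catechol rings joined directly: ring A (chain on C1, OH on C3 and C4, aryl on C5) and ring B (C1' bonded to C5, OH on C3' and C4', chain on C6'). Each ring carries the same side chain, eight methylene groups ending in a 2,6-dihydroxyphenyl ketone. The molecule is nevertheless not symmetrical, because the biaryl bond is ortho to O4 on ring A but para to O4' on ring B. There is no stereocentre, and the axis C5–C1', flanked only by O4 and the C6' methylene, should rotate freely, so nothing stereochemical has to be controlled. The fragile parts are the two free catechols (air oxidation to o-quinones, above all in base) and, to a lesser degree, the electron-rich resorcinol ketones; the catechols are therefore carried as methyl ethers up to the last step. The real difficulty is regiochemical: a 1,2,4,5-tetrasubstituted ring B with its chain ortho to a hindered biaryl bond must be joined to a 1,3,4,5-tetrasubstituted ring A, and an oxidative coupling of two monomers would not tell the positions apart. The key step uses the relationship between O4 of ring A and the first chain carbon on C6' of ring B. If that carbon is an ester carbonyl on O4, the atoms C5, C4, O4 and C=O form a four-atom tether between an ethynyl group on C5 and a propiolate alkyne. All six carbons of ring B can then come from three alkynes, with C3' and C4' arriving as C–B bonds that later become the catechol oxygens.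

## Logic of the disconnections

21 to 20: the four O–CH3 bonds of the two catechols are cut. The skeleton is not simplified, but every earlier intermediate becomes air-stable and tolerant of base, hydride and Grignard reagents. The forward step must cleave four aryl methyl ethers without harming two aryl ketones and four free phenols.

20 to 18 and two molecules of 19: the bond between each ketone carbon and its neighbouring methylene is cut. Both chain ends are identical, so one aldehyde and one operation supply both resorcinol ketones at the right oxidation level, and 18 is a plain bis-alkene. The forward step must be linear-selective on both alkenes and must not move the double bonds along the chains.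

18 to 17 and 6: the benzylic CH2–CH2 bond of the ring B chain is cut. The carbon left on ring B is the former lactone carbonyl, and the seven carbons removed are the same reagent that builds the ring A chain. The coupling must be faster than ionisation of an electron-rich benzylic bromide.

17 to 16 to 15 to 14: these are changes of functional group only (C–Br from C–OH from ester). In 15 to 14 the lactone is opened by hydroxide and all four oxygens are methylated in one operation. Direct addition of 6 to the lactone was rejected for two reasons:
- an aryl lactone tends to take up an alkyl Grignard reagent twice;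
- the mono-adduct is a cyclic hemiketal, whose ionic reduction passes through a cyclic benzyl aryl ether and not straight to the open chain.

The demand is that O-methylation of the freed phenoxide outruns re-closure of the lactone.

14 to 13: the two C–O bonds of ring B are traced back to C–B bonds, which oxidise with retention of position. The oxidation must spare the terminal alkene, and the lactone must survive or re-close.

13 to 11 and 12 (key step): the ring B bonds C1'–C6', C2'–C3' and C4'–C5' are cut. Cutting here turns a hindered tetrasubstituted biaryl into one benzene ring bearing two neighbouring alkynes plus a symmetrical third alkyne; it also removes the lactone ring and gives the right oxidation state at C3' and C4'. Atom mapping confirms that every carbon of 11 and 12 is in place in 13 (C20H22O3 + C14H24B2O4 = C34H46B2O7), so neither structure needs correction. The design of 11 is kept but sharpened: both alkynes stay unsubstituted, so that C2' and C5' arrive as CH, and the ester is made last. The forward step demands cross-cyclotrimerisation over self-reaction of 11 and a bystander alkene.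

11 to 9 and 10: the ester C–O bond is cut. An aryl propiolate is too reactive to carry through several steps, so it is formed immediately before use. This requires acylation of a doubly ortho-substituted phenol without conjugate addition to the ynoate.

9 to 8 to 7 to 4 and 6: the benzylic CH2–CH2 bond of the ring A chain is cut. The benzylic carbon is the aldehyde carbon of the starting material, so carbonyl addition followed by deoxygenation of the carbinol replaces a three-step halide sequence. The two silyl groups of 8 come off together. The forward steps require a benzylic cation that is reduced faster than it alkylates another arene.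

4 to 2 and 3, and 2 to 1; 6 from 5: the aryl–alkyne bond is cut at the iodide of 1, after the phenol has been silylated so that the ortho-alkynylphenol cannot close to a benzofuran under the coupling conditions. The Grignard reagent 6 comes from 5 and serves both chains.

## Other disconnections considered

Alternative 1: Ring A is cut at C1–C2 and C5–C6. In the forward direction the diene A1 (ring B with its ester chain on a (Z)-1-aryl-2,3-bis(trimethylsilyloxy)butadiene) and the nitroalkene A2 would combine in a thermal Diels–Alder reaction; loss of HNO2 with DBU and dehydrogenation with DDQ would then give the biaryl diester A3.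
- In its favour: the union is convergent and metal-free. The polarity of the partners should place the chain on C1 (the unsubstituted diene terminus attacks the carbon beta to the nitro group), and the ring A catechol appears directly.
- Against it: A1 is a moisture-sensitive bis-silyl enol ether that must be made with defined geometry from a 1-aryl-2,3-diketone, which itself needs ring B with its ortho chain already built; the ring B problem is therefore only moved. The aromatisation asks DDQ to remove two hydrogens next to electron-rich benzylic positions and a latent catechol. The two esters of A3 must afterwards be turned into aryl ketones one functional group at a time, with the catechol reprotected.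
- Comparison: on mechanism Alternative 1 is the better plan in one respect, since a concerted cycloaddition has no competing oligomerisation of a diyne and needs no precious metal. On regiocontrol the two plans are equal, each relying on a built-in bias. On structure and step economy the chosen plan is ahead: the cyclotrimerisation creates ring B with all four substituents in one step, and one double hydroacylation finishes both chain ends.

Alternative 2: Ring A is cut between its two oxygenated carbons, C3–C4. The adipate A4 would be closed with sodium and chlorotrimethylsilane (Rühlmann acyloin conditions) to the enediol bis-silyl ether A5.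
- In its favour: the ring closure is a classical six-membered acyloin, the terminal alkenes are inert to it, and the oxygens of ring A come from the ester carbonyls, so their positions are automatically right.
- Against it: A5 is four hydrogens short of a catechol. Its dehydrogenation would have to be done in the presence of two terminal alkenes and activated benzylic positions, where hydrogen transfer, alkene migration and over-oxidation compete. A4 needs its own multi-step assembly, again from a ring B that already has its ortho chain, and it carries two stereocentres that only produce diastereomer mixtures before they are destroyed.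
- Comparison: the acyloin step is the equal of the chosen key step in reliability of the ring closure itself, and the better one in reagent cost and in indifference towards the alkenes. It forms only one C–C bond and one ring, against three bonds and two rings, and it leaves ring A at the wrong oxidation level, so the overall sequence would be clearly longer.

Alternative 3: The bond between C6' of ring B and the first chain carbon is cut. The 2-arylphenol A6 and the keto aldehyde A7 would condense under BF3·OEt2; the oxocarbenium ion, held on O4, would alkylate ring B para to its 3-methoxy group and give the racemic 6H-benzo[c]chromene A8. Reductive cleavage of the benzylic C–O bond and demethylation would follow.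
- In its favour: this is the most convergent plan. The biaryl of A6 comes from an ordinary cross-coupling of a 3,4-dimethoxyphenyl unit, both complete ketone chains are present before the key step, and the site on ring B is fixed by the tether and by the para-methoxy group.
- Against it: a phenol is a weak partner for oxocarbenium formation with an enolisable aldehyde, and self-condensation of A7 or Lewis-acid binding at the ketones may compete. The stereocentre at C6 of A8 is made only to be erased, and the C–O bond has to be cut reductively beside two aryl ketones. Two different chain-bearing fragments must be prepared separately, and eight methyl ethers must be cleaved at the end.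
- Comparison: Alternative 3 is the better plan in convergence and in the small number of operations after the key step, and it is the equal of the chosen plan in regiocontrol, since both use a temporary ring through O4. The chosen plan is better in that no stereogenic C–O bond has to be removed next to ketones and in that one Grignard reagent and one aldehyde serve both chains. In total step count the two are expected to be close.

Key step: step 8

Assumption: ethynyltrimethylsilane 3 and the diborylalkyne 12 are treated as purchased materials.

## Steps

Step 1
Reactants: 1 5-iodovanillin (4-hydroxy-3-iodo-5-methoxybenzaldehyde)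
Product: 2 4-[(tert-butyldimethylsilyl)oxy]-3-iodo-5-methoxybenzaldehyde
Conditions: TBSCl (1.2 equiv), imidazole (2.5 equiv), DMF, rt
Reagents that add atoms: tert-butyldimethylsilyl chloride, CC(C)(C)[Si](C)(C)Cl
Why: O-silylation of an acidic phenol; the silyl ether prevents phenoxide-driven benzofuran closure in step 2, survives the Grignard addition, and is later removed together with the alkyne silyl group.

Step 2
Reactants: 2 4-[(tert-butyldimethylsilyl)oxy]-3-iodo-5-methoxybenzaldehyde; 3 ethynyltrimethylsilane
Product: 4 4-[(tert-butyldimethylsilyl)oxy]-3-methoxy-5-[(trimethylsilyl)ethynyl]benzaldehyde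
Conditions: PdCl2(PPh3)2 (2 mol%), CuI (4 mol%), Et3N/THF, 50 °C
Reagents that add atoms: none
Why: Sonogashira coupling; the aryl iodide, activated by the para-formyl group, should add readily to zerovalent palladium, and aldehyde and silyl ether are inert to the amine/copper acetylide conditions; coupling before chain attachment keeps any aryl iodide away from the Grignard reagent.

Step 3
Reactants: 5 7-bromohept-1-ene
Product: 6 hept-6-en-1-ylmagnesium bromide (THF solution, titrated, used in steps 4 and 13)
Conditions: Mg, I2 (cat.), THF, rt to 40 °C
Reagents that add atoms: magnesium, [Mg]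
Why: Grignard formation from a primary bromide; the hept-6-enyl radical closes only slowly (6-exo), so a cyclised reagent is not expected.

Step 4
Reactants: 4 4-[(tert-butyldimethylsilyl)oxy]-3-methoxy-5-[(trimethylsilyl)ethynyl]benzaldehyde; 6 hept-6-en-1-ylmagnesium bromide
Product: 7 rac-1-{4-[(tert-butyldimethylsilyl)oxy]-3-methoxy-5-[(trimethylsilyl)ethynyl]phenyl}oct-7-en-1-ol
Conditions: THF, −78 to 0 °C; aq. NH4Cl
Reagents that add atoms: none
Why: Grignard 1,2-addition to an aromatic aldehyde, with the silylated alkyne and the aryl silyl ether as spectators; the carbinol centre is formed without control as a racemate and is erased in step 5.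

Step 5
Reactants: 7 rac-1-{4-[(tert-butyldimethylsilyl)oxy]-3-methoxy-5-[(trimethylsilyl)ethynyl]phenyl}oct-7-en-1-ol
Product: 8 tert-butyl{2-methoxy-4-(oct-7-en-1-yl)-6-[(trimethylsilyl)ethynyl]phenoxy}dimethylsilane
Conditions: Et3SiH (3 equiv), CF3CO2H (5 equiv), CH2Cl2, 0 °C
Reagents that add atoms: none
Why: Ionic hydrogenation (Kursanov–Parnes deoxygenation): the benzylic cation, stabilised by the para-silyloxy group, is trapped by hydride from the silane, while the terminal alkene cannot form a comparably stable cation and should stay untouched; partial loss of the aryl silyl group would do no harm because step 6 removes it.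

Step 6
Reactants: 8 tert-butyl{2-methoxy-4-(oct-7-en-1-yl)-6-[(trimethylsilyl)ethynyl]phenoxy}dimethylsilane
Product: 9 2-ethynyl-6-methoxy-4-(oct-7-en-1-yl)phenol
Conditions: Bu4NF (2.2 equiv), AcOH (2.2 equiv), THF, 0 °C; used at once
Reagents that add atoms: none
Why: Fluoride-induced cleavage of both the O–Si and the C(sp)–Si bond in one operation; the acetic acid buffer keeps the phenol protonated so that 5-endo closure of the phenoxide onto the alkyne is not triggered.

Step 7
Reactants: 9 2-ethynyl-6-methoxy-4-(oct-7-en-1-yl)phenol; 10 propiolic acid
Product: 11 2-ethynyl-6-methoxy-4-(oct-7-en-1-yl)phenyl prop-2-ynoate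
Conditions: DCC (1.2 equiv), DMAP (2 mol%), CH2Cl2, −20 to 0 °C
Reagents that add atoms: none
Why: Carbodiimide (Steglich-type) esterification of a phenol; low temperature and only a trace of DMAP are chosen to suppress conjugate addition of nucleophiles to the ynoate, and the product is filtered through silica and used directly.

Step 8
Reactants: 11 2-ethynyl-6-methoxy-4-(oct-7-en-1-yl)phenyl prop-2-ynoate; 12 1,2-bis(4,4,5,5-tetramethyl-1,3,2-dioxaborolan-2-yl)ethyne
Product: 13 4-methoxy-2-(oct-7-en-1-yl)-8,9-bis(4,4,5,5-tetramethyl-1,3,2-dioxaborolan-2-yl)-6H-benzo[c]chromen-6-one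
Conditions: Cp*RuCl(cod) (10 mol%), 12 (3 equiv), ClCH2CH2Cl, 40 °C, 11 added over 4 h by syringe pump
Reagents that add atoms: none
Why: After loss of cod the divalent ruthenium fragment Cp*RuCl binds both alkynes of 11 and couples them oxidatively to a bicyclic tetravalent ruthenacycle in which the aryl-bearing alkyne carbon (future C1') and the carbonyl-bearing alkyne carbon (future C6') are joined. This first C–C bond closes the six-membered lactone (C5, C4, O4, carbonyl carbon, C6', C1'), which requires the aryl ester to turn into its s-cis conformation. Alkyne 12 then inserts into a Ru–C bond and reductive elimination forms C2'–C3' and C4'–C5', closing ring B as a benzene ring from three two-carbon units and releasing the catalyst. The closest known reaction type is the Cp*RuCl(cod)-catalysed (2+2+2) cycloaddition of tethered diynes, ester-tethered ones included, with alkynylboronates. No stereocentre is formed. Three selectivities are needed: cross- over homo-cyclotrimerisation, which slow addition of 11 to an excess of 12 should secure because 12 carries two bulky boryl groups and cannot trimerise with itself; the ortho placement of ring A and the carbonyl on ring B, which the four-atom tether fixes; and the positions of the two boron atoms, on which the symmetry of 12 leaves no choice. The terminal alkene is a weaker ligand than the alkynes and sits far from the metallacycle, and high dilution disfavours its intermolecular reaction.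

Step 9
Reactants: 13 4-methoxy-2-(oct-7-en-1-yl)-8,9-bis(4,4,5,5-tetramethyl-1,3,2-dioxaborolan-2-yl)-6H-benzo[c]chromen-6-one
Product: 14 8,9-dihydroxy-4-methoxy-2-(oct-7-en-1-yl)-6H-benzo[c]chromen-6-one
Conditions: 30% aq. H2O2, NaHCO3, THF/H2O, 0 °C to rt; then Na2S2O3, 1 M HCl
Reagents that add atoms: hydrogen peroxide, OO
Why: Oxidation of arylboronates: hydroperoxide adds to boron and the aryl group migrates from B to O at the same carbon, so both oxygens land on C3' and C4'; an unactivated alkene is inert to H2O2, and the acidic work-up re-closes any lactone opened by the mild base.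

Step 10
Reactants: 14 8,9-dihydroxy-4-methoxy-2-(oct-7-en-1-yl)-6H-benzo[c]chromen-6-one
Product: 15 methyl 2-[2,3-dimethoxy-5-(oct-7-en-1-yl)phenyl]-4,5-dimethoxybenzoate
Conditions: KOH (powdered, excess), MeI (excess), DMSO, rt, argon
Reagents that add atoms: iodomethane, CI; potassium hydroxide, [K+].[OH-]
Why: Hydroxide saponifies the aryl lactone, and the carboxylate and the three phenoxides are then O-methylated exhaustively (Williamson alkylation in DMSO); methylation of the freed ring A phenoxide makes the ring opening irreversible, and argon protects the catecholate from air.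

Step 11
Reactants: 15 methyl 2-[2,3-dimethoxy-5-(oct-7-en-1-yl)phenyl]-4,5-dimethoxybenzoate
Product: 16 {2-[2,3-dimethoxy-5-(oct-7-en-1-yl)phenyl]-4,5-dimethoxyphenyl}methanol
Conditions: LiAlH4, THF, 0 °C; Fieser work-up
Reagents that add atoms: none
Why: Hydride reduction of an ester to the primary alcohol; aryl ethers and the isolated alkene are inert to LiAlH4.

Step 12
Reactants: 16 {2-[2,3-dimethoxy-5-(oct-7-en-1-yl)phenyl]-4,5-dimethoxyphenyl}methanol
Product: 17 1-(bromomethyl)-2-[2,3-dimethoxy-5-(oct-7-en-1-yl)phenyl]-4,5-dimethoxybenzene
Conditions: PBr3 (0.4 equiv), Et2O, 0 °C; cold NaHCO3 wash; crude used at once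
Reagents that add atoms: phosphorus tribromide, BrP(Br)Br
Why: Conversion of a benzylic alcohol into the bromide through its phosphite ester; the dimethoxybenzyl bromide ionises easily, so it is kept cold and not stored.

Step 13
Reactants: 17 1-(bromomethyl)-2-[2,3-dimethoxy-5-(oct-7-en-1-yl)phenyl]-4,5-dimethoxybenzene; 6 hept-6-en-1-ylmagnesium bromide
Product: 18 2,3,4',5'-tetramethoxy-2',5-di(oct-7-en-1-yl)-1,1'-biphenyl
Conditions: 6 (1.5 equiv), Li2CuCl4 (3 mol%), THF, −78 to 0 °C
Reagents that add atoms: none
Why: Kochi copper-catalysed sp3–sp3 cross-coupling of a primary alkyl Grignard reagent with a benzylic bromide through an alkylcuprate; benzylic halides couple quickly at low temperature, and ethers and alkenes do not interfere.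

Step 14
Reactants: 18 2,3,4',5'-tetramethoxy-2',5-di(oct-7-en-1-yl)-1,1'-biphenyl; 19 2,6-dihydroxybenzaldehyde
Product: 20 9,9'-(2',3',4,5-tetramethoxy-[1,1'-biphenyl]-2,5'-diyl)bis[1-(2,6-dihydroxyphenyl)nonan-1-one]
Conditions: 19 (3 equiv), [RhCl(coe)2]2 (2.5 mol%), BINOL-derived phosphoramidite (10 mol%), K3PO4 (10 mol%), 1,4-dioxane, 70 °C
Reagents that add atoms: none
Why: Chelation-assisted intermolecular alkene hydroacylation with a salicylaldehyde: the phenoxide binds monovalent rhodium, C–H oxidative addition gives a chelated acyl rhodium hydride that resists decarbonylation, and linear hydride insertion followed by reductive elimination gives the linear ketone at each terminal alkene; no stereocentre arises.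

Step 15
Reactants: 20 9,9'-(2',3',4,5-tetramethoxy-[1,1'-biphenyl]-2,5'-diyl)bis[1-(2,6-dihydroxyphenyl)nonan-1-one]
Product: 21 9,9'-(2',3',4,5-tetrahydroxy-[1,1'-biphenyl]-2,5'-diyl)bis[1-(2,6-dihydroxyphenyl)nonan-1-one] (CNP0305015.0)
Conditions: BBr3 (12 equiv), CH2Cl2, −78 to 0 °C; then ice water, argon
Reagents that add atoms: none
Why: Lewis-acid cleavage of aryl methyl ethers (boron binds the ether oxygen, bromide attacks the methyl group); aryl ketones are stable and the free phenols are only converted temporarily into borates that hydrolyse on work-up, which is done with exclusion of air to protect the catechols.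

## Compound list

1 | 5-iodovanillin (4-hydroxy-3-iodo-5-methoxybenzaldehyde) | COc1cc(C=O)cc(I)c1O | starting material
2 | 4-[(tert-butyldimethylsilyl)oxy]-3-iodo-5-methoxybenzaldehyde | COc1cc(C=O)cc(I)c1O[Si](C)(C)C(C)(C)C | intermediate
3 | ethynyltrimethylsilane | C#C[Si](C)(C)C | starting material
4 | 4-[(tert-butyldimethylsilyl)oxy]-3-methoxy-5-[(trimethylsilyl)ethynyl]benzaldehyde | COc1cc(C=O)cc(C#C[Si](C)(C)C)c1O[Si](C)(C)C(C)(C)C | intermediate
5 | 7-bromohept-1-ene | C=CCCCCCBr | starting material
6 | hept-6-en-1-ylmagnesium bromide | C=CCCCCC[Mg]Br | intermediate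
7 | rac-1-{4-[(tert-butyldimethylsilyl)oxy]-3-methoxy-5-[(trimethylsilyl)ethynyl]phenyl}oct-7-en-1-ol | COc1cc(C(O)CCCCCC=C)cc(C#C[Si](C)(C)C)c1O[Si](C)(C)C(C)(C)C | intermediate
8 | tert-butyl{2-methoxy-4-(oct-7-en-1-yl)-6-[(trimethylsilyl)ethynyl]phenoxy}dimethylsilane | COc1cc(CCCCCCC=C)cc(C#C[Si](C)(C)C)c1O[Si](C)(C)C(C)(C)C | intermediate
9 | 2-ethynyl-6-methoxy-4-(oct-7-en-1-yl)phenol | COc1cc(CCCCCCC=C)cc(C#C)c1O | intermediate
10 | propiolic acid | C#CC(=O)O | starting material
11 | 2-ethynyl-6-methoxy-4-(oct-7-en-1-yl)phenyl prop-2-ynoate | C=CCCCCCCc1cc(OC)c(OC(=O)C#C)c(C#C)c1 | intermediate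
12 | 1,2-bis(4,4,5,5-tetramethyl-1,3,2-dioxaborolan-2-yl)ethyne | CC1(C)OB(C#CB2OC(C)(C)C(C)(C)O2)OC1(C)C | starting material
13 | 4-methoxy-2-(oct-7-en-1-yl)-8,9-bis(4,4,5,5-tetramethyl-1,3,2-dioxaborolan-2-yl)-6H-benzo[c]chromen-6-one | C=CCCCCCCc1cc(OC)c2OC(=O)c3cc(B4OC(C)(C)C(C)(C)O4)c(B4OC(C)(C)C(C)(C)O4)cc3-c2c1 | intermediate
14 | 8,9-dihydroxy-4-methoxy-2-(oct-7-en-1-yl)-6H-benzo[c]chromen-6-one | C=CCCCCCCc1cc(OC)c2OC(=O)c3cc(O)c(O)cc3-c2c1 | intermediate
15 | methyl 2-[2,3-dimethoxy-5-(oct-7-en-1-yl)phenyl]-4,5-dimethoxybenzoate | C=CCCCCCCc1cc(OC)c(OC)c(-c2cc(OC)c(OC)cc2C(=O)OC)c1 | intermediate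
16 | {2-[2,3-dimethoxy-5-(oct-7-en-1-yl)phenyl]-4,5-dimethoxyphenyl}methanol | C=CCCCCCCc1cc(OC)c(OC)c(-c2cc(OC)c(OC)cc2CO)c1 | intermediate
17 | 1-(bromomethyl)-2-[2,3-dimethoxy-5-(oct-7-en-1-yl)phenyl]-4,5-dimethoxybenzene | C=CCCCCCCc1cc(OC)c(OC)c(-c2cc(OC)c(OC)cc2CBr)c1 | intermediate
18 | 2,3,4',5'-tetramethoxy-2',5-di(oct-7-en-1-yl)-1,1'-biphenyl | C=CCCCCCCc1cc(OC)c(OC)c(-c2cc(OC)c(OC)cc2CCCCCCC=C)c1 | intermediate
19 | 2,6-dihydroxybenzaldehyde | O=Cc1c(O)cccc1O | starting material
20 | 9,9'-(2',3',4,5-tetramethoxy-[1,1'-biphenyl]-2,5'-diyl)bis[1-(2,6-dihydroxyphenyl)nonan-1-one] | O=C(CCCCCCCCc1cc(OC)c(OC)c(-c2cc(OC)c(OC)cc2CCCCCCCCC(=O)c2c(O)cccc2O)c1)c1c(O)cccc1O | intermediate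
21 | 9,9'-(2',3',4,5-tetrahydroxy-[1,1'-biphenyl]-2,5'-diyl)bis[1-(2,6-dihydroxyphenyl)nonan-1-one] (CNP0305015.0) | O=C(CCCCCCCCc1cc(O)c(O)c(-c2cc(O)c(O)cc2CCCCCCCCC(=O)c2c(O)cccc2O)c1)c1c(O)cccc1O | target

## Step count and least certain steps

Total: 15 steps. Longest linear sequence: 14 steps (from 1 to 21 through steps 1, 2 and 4 to 15); step 3 is the side branch that makes 6 for steps 4 and 13.

Step 8 (key step). The ruthenacycle may react with a second molecule of 11 instead of the hindered alkyne 12 (homo-oligomerisation), and the oxidative coupling across a six-membered ester tether may be slow enough for the aryl propiolate to decompose or for the alkene to be drawn in. Fallback: the biaryl is made by cross-coupling instead of cyclotrimerisation, setting out from 1 and returning at 15. O-methylation of 1 (MeI, K2CO3, DMF) would give 3-iodo-4,5-dimethoxybenzaldehyde F1. Addition of 6 gives rac-1-(3-iodo-4,5-dimethoxyphenyl)oct-7-en-1-ol F2, and Et3SiH/CF3CO2H gives 1-iodo-2,3-dimethoxy-5-(oct-7-en-1-yl)benzene F3. Miyaura borylation (B2pin2, PdCl2(dppf), KOAc, dioxane, 80 °C) gives 2-[2,3-dimethoxy-5-(oct-7-en-1-yl)phenyl]-4,4,5,5-tetramethyl-1,3,2-dioxaborolane F4. Suzuki–Miyaura coupling of F4 with purchased methyl 2-bromo-4,5-dimethoxybenzoate (Pd(OAc)2, SPhos, K3PO4, toluene/H2O, 80 °C) gives 15. This conventional route would reach 15 in fewer steps than the main route.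

Step 14. Decarbonylation of the acyl rhodium hydride may stop the catalyst before the second alkene has reacted; branched insertion and migration of the double bonds along the chains are the other dangers, and all of them count twice. Fallback: the ketone ends are built by cross-metathesis, setting out from 18 and returning at 21. Vinylmagnesium bromide adds to purchased 2,6-dimethoxybenzaldehyde to give rac-1-(2,6-dimethoxyphenyl)prop-2-en-1-ol F5, and MnO2 oxidises it to 1-(2,6-dimethoxyphenyl)prop-2-en-1-one F6. Double cross-metathesis of 18 with F6 (second-generation Grubbs catalyst, CH2Cl2, 40 °C) gives (2E,2'E)-9,9'-(2',3',4,5-tetramethoxy-[1,1'-biphenyl]-2,5'-diyl)bis[1-(2,6-dimethoxyphenyl)non-2-en-1-one] F7. Hydrogenation of the enone double bonds (H2, Pd/C, EtOAc) gives 9,9'-(2',3',4,5-tetramethoxy-[1,1'-biphenyl]-2,5'-diyl)bis[1-(2,6-dimethoxyphenyl)nonan-1-one] F8, and BBr3 cleaves all eight methyl ethers to 21.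

Step 13 (with step 12). The electron-rich benzylic bromide may ionise before it couples, with ring closure by the neighbouring ring A methoxy oxygen and loss of a methyl group; homocoupling of the bromide is the second risk. Fallback: carbonyl addition and ionic deoxygenation replace the substitution, setting out from 16 and returning at 18. MnO2 oxidises 16 to 2-[2,3-dimethoxy-5-(oct-7-en-1-yl)phenyl]-4,5-dimethoxybenzaldehyde F9. Addition of 6 gives rac-1-{2-[2,3-dimethoxy-5-(oct-7-en-1-yl)phenyl]-4,5-dimethoxyphenyl}oct-7-en-1-ol F10, and Et3SiH with BF3·OEt2 (CH2Cl2, −78 °C) reduces F10 to 18.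

Step 10. Ring opening may lag behind methylation, leaving the methylated lactone, and the catecholate may be oxidised by traces of air; slow migration of the terminal double bond in the strongly basic medium is also possible. Fallback: the lactone is reduced before the last phenol is methylated, setting out from 14 and returning at 16. K2CO3 and MeI in acetone give 4,8,9-trimethoxy-2-(oct-7-en-1-yl)-6H-benzo[c]chromen-6-one F11. LiAlH4 gives 2-[2-(hydroxymethyl)-4,5-dimethoxyphenyl]-6-methoxy-4-(oct-7-en-1-yl)phenol F12, and K2CO3 and MeI in acetone methylate only the phenol of F12 to give 16.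

Step 7. Conjugate addition of the phenol or of DMAP to the ynoate, rearrangement of the activated acid to the N-acylurea, and closure of 9 to a benzofuran may all lower the return of this acylation. Fallback: the propiolate is introduced in silyl-masked form, setting out from 9 and returning at 11. Purchased 3-(trimethylsilyl)propiolic acid and DCC acylate 9 to 2-ethynyl-6-methoxy-4-(oct-7-en-1-yl)phenyl 3-(trimethylsilyl)prop-2-ynoate F13. Buffered fluoride (Bu4NF, AcOH, THF, −78 °C) then removes the very labile ynoate silyl group from F13 to give 11.

## Further compounds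

F1 | step 8 | 3-iodo-4,5-dimethoxybenzaldehyde | COc1cc(C=O)cc(I)c1OC
F2 | step 8 | rac-1-(3-iodo-4,5-dimethoxyphenyl)oct-7-en-1-ol | COc1cc(C(O)CCCCCC=C)cc(I)c1OC
F3 | step 8 | 1-iodo-2,3-dimethoxy-5-(oct-7-en-1-yl)benzene | COc1cc(CCCCCCC=C)cc(I)c1OC
F4 | step 8 | 2-[2,3-dimethoxy-5-(oct-7-en-1-yl)phenyl]-4,4,5,5-tetramethyl-1,3,2-dioxaborolane | COc1cc(CCCCCCC=C)cc(B2OC(C)(C)C(C)(C)O2)c1OC
F5 | step 14 | rac-1-(2,6-dimethoxyphenyl)prop-2-en-1-ol | C=CC(O)c1c(OC)cccc1OC
F6 | step 14 | 1-(2,6-dimethoxyphenyl)prop-2-en-1-one | C=CC(=O)c1c(OC)cccc1OC
F7 | step 14 | (2E,2'E)-9,9'-(2',3',4,5-tetramethoxy-[1,1'-biphenyl]-2,5'-diyl)bis[1-(2,6-dimethoxyphenyl)non-2-en-1-one] | O=C(/C=C/CCCCCCc1cc(OC)c(OC)c(-c2cc(OC)c(OC)cc2CCCCCC/C=C/C(=O)c2c(OC)cccc2OC)c1)c1c(OC)cccc1OC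
F8 | step 14 | 9,9'-(2',3',4,5-tetramethoxy-[1,1'-biphenyl]-2,5'-diyl)bis[1-(2,6-dimethoxyphenyl)nonan-1-one] | O=C(CCCCCCCCc1cc(OC)c(OC)c(-c2cc(OC)c(OC)cc2CCCCCCCCC(=O)c2c(OC)cccc2OC)c1)c1c(OC)cccc1OC
F9 | step 13 | 2-[2,3-dimethoxy-5-(oct-7-en-1-yl)phenyl]-4,5-dimethoxybenzaldehyde | C=CCCCCCCc1cc(OC)c(OC)c(-c2cc(OC)c(OC)cc2C=O)c1
F10 | step 13 | rac-1-{2-[2,3-dimethoxy-5-(oct-7-en-1-yl)phenyl]-4,5-dimethoxyphenyl}oct-7-en-1-ol | C=CCCCCCCc1cc(OC)c(OC)c(-c2cc(OC)c(OC)cc2C(O)CCCCCC=C)c1
F11 | step 10 | 4,8,9-trimethoxy-2-(oct-7-en-1-yl)-6H-benzo[c]chromen-6-one | C=CCCCCCCc1cc(OC)c2OC(=O)c3cc(OC)c(OC)cc3-c2c1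
F12 | step 10 | 2-[2-(hydroxymethyl)-4,5-dimethoxyphenyl]-6-methoxy-4-(oct-7-en-1-yl)phenol | C=CCCCCCCc1cc(OC)c(O)c(-c2cc(OC)c(OC)cc2CO)c1
F13 | step 7 | 2-ethynyl-6-methoxy-4-(oct-7-en-1-yl)phenyl 3-(trimethylsilyl)prop-2-ynoate | C=CCCCCCCc1cc(OC)c(OC(=O)C#C[Si](C)(C)C)c(C#C)c1
A1 | alternative 1 | methyl 9-{2-[(1Z)-2,3-bis(trimethylsilyloxy)buta-1,3-dien-1-yl]-4,5-dimethoxyphenyl}nonanoate | C[Si](C)(C)O/C(=C\c1cc(OC)c(OC)cc1CCCCCCCCC(=O)OC)C(=C)O[Si](C)(C)C
A2 | alternative 1 | methyl (E)-11-nitroundec-10-enoate | COC(=O)CCCCCCCC/C=C/[N+](=O)[O-]
A3 | alternative 1 | methyl 9-{2-[2,3-dihydroxy-5-(9-methoxy-9-oxononyl)phenyl]-4,5-dimethoxyphenyl}nonanoate | COC(=O)CCCCCCCCc1cc(O)c(O)c(-c2cc(OC)c(OC)cc2CCCCCCCCC(=O)OC)c1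
A4 | alternative 2 | dimethyl 2-[4,5-dimethoxy-2-(oct-7-en-1-yl)phenyl]-4-(oct-7-en-1-yl)hexanedioate (diastereomer mixture) | COC(=O)CC(CCCCCCC=C)CC(C(=O)OC)c1cc(OC)c(OC)cc1CCCCCCC=C
A5 | alternative 2 | 3-[4,5-dimethoxy-2-(oct-7-en-1-yl)phenyl]-5-(oct-7-en-1-yl)-1,2-bis(trimethylsilyloxy)cyclohexene (diastereomer mixture) | C[Si](C)(C)OC1=C(O[Si](C)(C)C)C(c2cc(OC)c(OC)cc2CCCCCCC=C)CC(CCCCCCC=C)C1
A6 | alternative 3 | 9-[3-(3,4-dimethoxyphenyl)-4-hydroxy-5-methoxyphenyl]-1-(2,6-dimethoxyphenyl)nonan-1-one | COc1cc(CCCCCCCCC(=O)c2c(OC)cccc2OC)cc(-c2ccc(OC)c(OC)c2)c1O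
A7 | alternative 3 | 9-(2,6-dimethoxyphenyl)-9-oxononanal | O=CCCCCCCCC(=O)c1c(OC)cccc1OC
A8 | alternative 3 | rac-1-(2,6-dimethoxyphenyl)-9-{6-[8-(2,6-dimethoxyphenyl)-8-oxooctyl]-4,8,9-trimethoxy-6H-benzo[c]chromen-2-yl}nonan-1-one | COc1cc(CCCCCCCCC(=O)c4c(OC)cccc4OC)cc2-c3cc(OC)c(OC)cc3C(CCCCCCCC(=O)c3c(OC)cccc3OC)Oc12
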